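**Plan**

- Retrosynthesis: the four O–CH3 bonds are cut last. In the chlorodaidzein unit, O1–C8a and C8–Cl are then cut together.
- Enabling feature: C8a (bearing O1) and C8 (bearing Cl) are neighbouring carbons of ring A of the chlorodaidzein unit, and C8 has the oxygen-bearing C7 on its other side. This is the pattern of a 3-alkoxyaryne that takes an oxygen nucleophile at the distal carbon and an electrophile at the proximal one.
- Further cuts: C2–C3 (formyl carbon), C3–C4 (benzylzinc plus aldehyde), the diaryl ether C–O bond (SNAr) and the C8–O bond of the genistein unit.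
- Forward: 3-methoxyphenol gives the ortho-silyl aryl triflate aldehyde 12 (steps 1–4). Genistein, whose rings are carried intact, gives benzyl chloride 21 (steps 5–10). The halves are joined through benzylzinc 22, then oxidised and formylated (steps 11–13).
- Ring C of the chloro unit is the only ring built and closes in step 14; global demethylation (step 15) ends the route.
- Stereochemistry: the target has no stereocentre. The carbinol carbon of 23 and the α-carbon of 26 are racemic and vanish.

Key step: step 14

Remark: 26 is drawn as the keto-aldehyde but should exist largely as its hydroxymethylene (enol) tautomer. Carbamate 10 may equilibrate with a cyclic N,O-hemiaminal, which step 4 funnels to the same phenoxide.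

**Route**

Step 1
Reactants: 1 3-methoxyphenol
Product: 2 3-methoxyphenyl N-isopropylcarbamate
Conditions: i-PrNCO (1.2 equiv), Et3N (0.1 equiv), CH2Cl2, rt
Reagents that add atoms: isopropyl isocyanate, CC(C)N=C=O
Why: Amine-catalysed addition of the phenol to the isocyanate (carbamoylation) installs a strong ortho-directing group that can later be removed under mild base.

Step 2
Reactants: 2 3-methoxyphenyl N-isopropylcarbamate
Product: 6 3-methoxy-2-(trimethylsilyl)phenyl N-isopropylcarbamate, via N-TBS carbamate 3 (not isolated), via aryllithium 4 (not isolated), via N-TBS C-silyl carbamate 5 (not isolated)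
Conditions: t-BuMe2SiOTf (1.1 equiv), TMEDA (1.1 equiv), Et2O, 0 °C → rt; n-BuLi (2.1 equiv), TMEDA (2 equiv), −78 °C; Me3SiCl, −78 °C → rt; 1 M aq. NaHSO4, 0 °C
Reagents that add atoms: chlorotrimethylsilane, C[Si](C)(C)Cl
Why: Directed ortho-metalation of the carbamate, N-silylated in the flask with the bulky tert-butyldimethylsilyl group that shields the carbonyl from butyllithium, should occur at the carbon between the carbamate and methoxy oxygens where both directors cooperate, the aryllithium is C-silylated by Me3SiCl, and the N–Si bond is hydrolysed in the brief cold bisulfate work-up, which is too mild to protodesilylate the ring.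

Step 3
Reactants: 6 3-methoxy-2-(trimethylsilyl)phenyl N-isopropylcarbamate
Product: 10 6-formyl-3-methoxy-2-(trimethylsilyl)phenyl N-isopropylcarbamate, via bis(trimethylsilyl) carbamate 7 (not isolated), via aryllithium 8 (not isolated), via hemiaminal alkoxide 9 (not isolated)
Conditions: Me3SiOTf (1.1 equiv), TMEDA (1.1 equiv), Et2O, 0 °C → rt; n-BuLi (2.1 equiv), TMEDA (2 equiv), −78 °C; DMF, −78 → 0 °C; aq. NH4Cl
Reagents that add atoms: N,N-dimethylformamide, CN(C)C=O
Why: A second directed ortho-metalation, now under transient N-trimethylsilyl protection that is shed on neutral aqueous work-up so that the aldehyde and the aryl–silicon bond see no acid, should place lithium at the only free position ortho to the carbamate (a stronger director than methoxy, the doubly activated site being blocked by silicon), and DMF formylates it.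

Step 4
Reactants: 10 6-formyl-3-methoxy-2-(trimethylsilyl)phenyl N-isopropylcarbamate
Product: 12 6-formyl-3-methoxy-2-(trimethylsilyl)phenyl trifluoromethanesulfonate, via silyl salicylaldehyde 11 (not isolated)
Conditions: Et2NH, DBU, MeCN, 40 °C; then PhNTf2, rt
Reagents that add atoms: N-phenylbis(trifluoromethanesulfonimide), O=S(=O)(N(c1ccccc1)S(=O)(=O)C(F)(F)F)C(F)(F)F
Why: E1cB cleavage of the N-monoalkyl carbamate (the expelled isocyanate is trapped by Et2NH) frees the phenoxide, which is O-triflated in the same flask; the medium is basic throughout, so the aryl–silicon bond between two oxygens is not exposed to protodesilylation.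

Step 5
Reactants: 13 genistein
Product: 14 5,7,4'-tri-O-methylgenistein
Conditions: Me2SO4 (excess), K2CO3, acetone, reflux
Reagents that add atoms: dimethyl sulfate, COS(=O)(=O)OC
Why: Williamson O-methylation of all three phenols, with excess reagent and prolonged reflux for the hydrogen-bonded 5-OH, gives ethers that survive every later step.

Step 6
Reactants: 14 5,7,4'-tri-O-methylgenistein
Product: 15 8-iodo-5,7,4'-tri-O-methylgenistein
Conditions: I2, CF3CO2Ag, CH2Cl2, 0 °C → rt
Reagents that add atoms: iodine, [I][I]
Why: Electrophilic aromatic iodination of a 5,7-dialkoxychromone is expected at C8, which is activated by O1, the ortho 7-OMe and the para 5-OMe and is less crowded than C6 between two methoxy groups.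

Step 7
Reactants: 15 8-iodo-5,7,4'-tri-O-methylgenistein
Product: 17 8-hydroxy-5,7,4'-tri-O-methylgenistein, via pinacol boronate 16 (not isolated)
Conditions: B2pin2, Pd2(dba)3 (cat.), XPhos (cat.), KOAc, 1,4-dioxane, 90 °C; then 30% aq. H2O2, NaHCO3, THF, 0 °C → rt
Reagents that add atoms: hydrogen peroxide, OO
Why: Miyaura borylation with a bulky biarylphosphine catalyst suited to doubly ortho-substituted halides, then boron-to-oxygen aryl migration with hydroperoxide under weakly basic conditions that should spare the chromone.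

Step 8
Reactants: 17 8-hydroxy-5,7,4'-tri-O-methylgenistein; 18 4-fluorobenzaldehyde
Product: 19 4-[(5,7-dimethoxy-3-(4-methoxyphenyl)-4-oxochromen-8-yl)oxy]benzaldehyde
Conditions: K2CO3, DMF, 90 °C
Reagents that add atoms: none
Why: Nucleophilic aromatic substitution (SNAr) of fluoride, activated by the para-formyl group, by the C8 phenoxide forms the diaryl ether in anhydrous medium that the chromone tolerates.

Step 9
Reactants: 19 4-[(5,7-dimethoxy-3-(4-methoxyphenyl)-4-oxochromen-8-yl)oxy]benzaldehyde
Product: 20 8-[4-(hydroxymethyl)phenoxy]-5,7,4'-tri-O-methylgenistein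
Conditions: NaBH4 (0.5 equiv), THF–MeOH, −10 °C
Reagents that add atoms: none
Why: Hydride reduction should be selective because the aldehyde is far more electrophilic than the vinylogous-ester carbonyl of the chromone at low temperature with limited borohydride.

Step 10
Reactants: 20 8-[4-(hydroxymethyl)phenoxy]-5,7,4'-tri-O-methylgenistein
Product: 21 8-[4-(chloromethyl)phenoxy]-5,7,4'-tri-O-methylgenistein
Conditions: SOCl2, DMF (cat.), CH2Cl2, 0 °C → rt
Reagents that add atoms: thionyl chloride, ClS(Cl)=O
Why: Chlorodehydroxylation through the chlorosulfite is fast for an aryloxy-activated benzylic alcohol and touches nothing else.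

Step 11
Reactants: 21 8-[4-(chloromethyl)phenoxy]-5,7,4'-tri-O-methylgenistein; 12 6-formyl-3-methoxy-2-(trimethylsilyl)phenyl trifluoromethanesulfonate
Product: 23 racemic 1-[4-methoxy-2-(trifluoromethanesulfonyloxy)-3-(trimethylsilyl)phenyl]-2-{4-[(tri-O-methylgenistein-8-yl)oxy]phenyl}ethanol, via benzylzinc chloride 22 (not isolated)
Conditions: Zn dust, LiCl, THF, 25 °C; then 12, MgCl2, THF, 0 → 25 °C; aq. NH4Cl
Reagents that add atoms: none
Why: LiCl-promoted oxidative insertion of zinc into the benzylic C–Cl bond gives a benzylzinc reagent that tolerates the chromone, the aryl triflate and the aryl silane and undergoes 1,2-addition to the aldehyde; the new carbinol centre is racemic and is erased in step 12.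

Step 12
Reactants: 23 racemic carbinol
Product: 24 1-[4-methoxy-2-(trifluoromethanesulfonyloxy)-3-(trimethylsilyl)phenyl]-2-{4-[(tri-O-methylgenistein-8-yl)oxy]phenyl}ethanone
Conditions: Dess–Martin periodinane, CH2Cl2, rt
Reagents that add atoms: none
Why: Dess–Martin oxidation converts the secondary benzylic alcohol to the deoxybenzoin under neutral conditions compatible with triflate, silane and chromone.

Step 13
Reactants: 24 deoxybenzoin
Product: 26 3-[4-methoxy-2-(trifluoromethanesulfonyloxy)-3-(trimethylsilyl)phenyl]-3-oxo-2-{4-[(tri-O-methylgenistein-8-yl)oxy]phenyl}propanal, via lithium enolate 25 (not isolated)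
Conditions: LiN(SiMe3)2 (1.2 equiv), THF, −78 °C; CF3CH2OCHO, −78 → −30 °C; aq. NH4Cl
Reagents that add atoms: 2,2,2-trifluoroethyl formate, O=COCC(F)(F)F
Why: Crossed Claisen formylation of the deoxybenzoin enolate, the classical entry to isoflavone precursors, is run with an activated formate at low temperature so that the ortho triflate never meets a nucleophilic alkoxide.

Step 14
Reactants: 26 formyl ketone; 27 hexachloroethane
Product: 31 tetra-O-methyl bisoflavolin H, via potassium enolate 28 (not isolated), via aryne 29 (not isolated), via arylpotassium 30 (not isolated)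
Conditions: KH (1.0 equiv), THF, 0 °C; then C2Cl6 (5 equiv), KF (3 equiv), 18-crown-6 (3 equiv), THF, 0 °C → rt
Reagents that add atoms: none
Why: Proposed new method: fluoride removes the silyl group at C8 and triflate leaves from C8a, so the C8a≡C8 aryne 29 forms with the formyl-enolate oxygen already in the ring plane, and this oxygen adds to C8a to close ring C in a 6-exo-dig mode, attack through carbon or the ketone oxygen being excluded because either would need a four-membered ring. The C8 anion 30 that results lies between O1 and the methoxy-bearing C7, the polarity that the inductive effect of a 3-alkoxy group favours in aryne additions, and it abstracts chlorine from C2Cl6, whose pentachloroethyl anion collapses to tetrachloroethene and chloride. The closest known reactions are three-component aryne couplings that add a heteroatom nucleophile and a halogen electrophile across the triple bond, and O-arylations of arynes by oxygen nucleophiles that end in ring closure; using the oxygen of a tethered 1,3-dicarbonyl enolate with a chlorine trap is the new element. No stereocentre is formed. The step needs O- over C-arylation and addition at C8a (both secured by tether length, the coplanar enolate and the C7 methoxy group) and chlorine transfer faster than protonation, for which the enolate is pre-formed with KH so that only H2 leaves, the fluoride source is anhydrous and excess C2Cl6 is present before the aryne appears.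

Step 15
Reactants: 31 tetra-O-methyl bisoflavolin H
Product: 32 bisoflavolin H
Conditions: BBr3 (12 equiv), CH2Cl2, −78 °C → rt; then MeOH, H2O
Reagents that add atoms: none
Why: Lewis-acid cleavage of the four aryl methyl ethers by BBr3 should leave the chromone carbonyls, the diaryl ether and the aryl chloride untouched.

**Compound list**

1 | 3-methoxyphenol | COc1cccc(O)c1 | starting material
2 | 3-methoxyphenyl N-isopropylcarbamate | COc1cccc(OC(=O)NC(C)C)c1 | intermediate
3 | 3-methoxyphenyl N-(tert-butyldimethylsilyl)-N-isopropylcarbamate (not isolated) | COc1cccc(OC(=O)N(C(C)C)[Si](C)(C)C(C)(C)C)c1 | intermediate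
4 | 2-lithio-3-methoxyphenyl N-(tert-butyldimethylsilyl)-N-isopropylcarbamate (not isolated) | COc1cccc(OC(=O)N(C(C)C)[Si](C)(C)C(C)(C)C)c1[Li] | intermediate
5 | 3-methoxy-2-(trimethylsilyl)phenyl N-(tert-butyldimethylsilyl)-N-isopropylcarbamate (not isolated) | COc1cccc(OC(=O)N(C(C)C)[Si](C)(C)C(C)(C)C)c1[Si](C)(C)C | intermediate
6 | 3-methoxy-2-(trimethylsilyl)phenyl N-isopropylcarbamate | COc1cccc(OC(=O)NC(C)C)c1[Si](C)(C)C | intermediate
7 | 3-methoxy-2-(trimethylsilyl)phenyl N-isopropyl-N-(trimethylsilyl)carbamate (not isolated) | COc1cccc(OC(=O)N(C(C)C)[Si](C)(C)C)c1[Si](C)(C)C | intermediate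
8 | 6-lithio-3-methoxy-2-(trimethylsilyl)phenyl N-isopropyl-N-(trimethylsilyl)carbamate (not isolated) | COc1ccc([Li])c(OC(=O)N(C(C)C)[Si](C)(C)C)c1[Si](C)(C)C | intermediate
9 | lithium hemiaminal alkoxide from 8 and DMF (not isolated, configuration at the transient carbon undefined) | COc1ccc(C(O[Li])N(C)C)c(OC(=O)N(C(C)C)[Si](C)(C)C)c1[Si](C)(C)C | intermediate
10 | 6-formyl-3-methoxy-2-(trimethylsilyl)phenyl N-isopropylcarbamate | COc1ccc(C=O)c(OC(=O)NC(C)C)c1[Si](C)(C)C | intermediate
11 | 2-hydroxy-4-methoxy-3-(trimethylsilyl)benzaldehyde (present as its DBU salt, not isolated) | COc1ccc(C=O)c(O)c1[Si](C)(C)C | intermediate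
12 | 6-formyl-3-methoxy-2-(trimethylsilyl)phenyl trifluoromethanesulfonate | COc1ccc(C=O)c(OS(=O)(=O)C(F)(F)F)c1[Si](C)(C)C | intermediate
13 | genistein | O=c1c(-c2ccc(O)cc2)coc2cc(O)cc(O)c12 | starting material
14 | 5,7,4'-tri-O-methylgenistein (5,7-dimethoxy-3-(4-methoxyphenyl)chromen-4-one) | COc1ccc(-c2coc3cc(OC)cc(OC)c3c2=O)cc1 | intermediate
15 | 8-iodo-5,7,4'-tri-O-methylgenistein | Ic1c(OC)cc(OC)c2c(=O)c(-c3ccc(OC)cc3)coc12 | intermediate
16 | 8-(4,4,5,5-tetramethyl-1,3,2-dioxaborolan-2-yl)-5,7,4'-tri-O-methylgenistein (not isolated) | COc1ccc(-c2coc3c(B4OC(C)(C)C(C)(C)O4)c(OC)cc(OC)c3c2=O)cc1 | intermediate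
17 | 8-hydroxy-5,7,4'-tri-O-methylgenistein | COc1ccc(-c2coc3c(O)c(OC)cc(OC)c3c2=O)cc1 | intermediate
18 | 4-fluorobenzaldehyde | O=Cc1ccc(F)cc1 | starting material
19 | 4-[(5,7-dimethoxy-3-(4-methoxyphenyl)-4-oxochromen-8-yl)oxy]benzaldehyde | COc1ccc(-c2coc3c(Oc4ccc(C=O)cc4)c(OC)cc(OC)c3c2=O)cc1 | intermediate
20 | 8-[4-(hydroxymethyl)phenoxy]-5,7-dimethoxy-3-(4-methoxyphenyl)chromen-4-one | COc1ccc(-c2coc3c(Oc4ccc(CO)cc4)c(OC)cc(OC)c3c2=O)cc1 | intermediate
21 | 8-[4-(chloromethyl)phenoxy]-5,7-dimethoxy-3-(4-methoxyphenyl)chromen-4-one | COc1ccc(-c2coc3c(Oc4ccc(CCl)cc4)c(OC)cc(OC)c3c2=O)cc1 | intermediate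
22 | benzylzinc chloride from 21 (not isolated) | COc1ccc(-c2coc3c(Oc4ccc(C[Zn]Cl)cc4)c(OC)cc(OC)c3c2=O)cc1 | intermediate
23 | racemic 1-[4-methoxy-2-(trifluoromethanesulfonyloxy)-3-(trimethylsilyl)phenyl]-2-{4-[(5,7-dimethoxy-3-(4-methoxyphenyl)-4-oxochromen-8-yl)oxy]phenyl}ethanol | COc1ccc(C(O)Cc2ccc(Oc3c(OC)cc(OC)c4c(=O)c(-c5ccc(OC)cc5)coc34)cc2)c(OS(=O)(=O)C(F)(F)F)c1[Si](C)(C)C | intermediate
24 | 1-[4-methoxy-2-(trifluoromethanesulfonyloxy)-3-(trimethylsilyl)phenyl]-2-{4-[(5,7-dimethoxy-3-(4-methoxyphenyl)-4-oxochromen-8-yl)oxy]phenyl}ethanone | COc1ccc(C(=O)Cc2ccc(Oc3c(OC)cc(OC)c4c(=O)c(-c5ccc(OC)cc5)coc34)cc2)c(OS(=O)(=O)C(F)(F)F)c1[Si](C)(C)C | intermediate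
25 | lithium enolate of 24 (not isolated, double-bond geometry not fixed) | COc1ccc(C(O[Li])=Cc2ccc(Oc3c(OC)cc(OC)c4c(=O)c(-c5ccc(OC)cc5)coc34)cc2)c(OS(=O)(=O)C(F)(F)F)c1[Si](C)(C)C | intermediate
26 | 3-[4-methoxy-2-(trifluoromethanesulfonyloxy)-3-(trimethylsilyl)phenyl]-3-oxo-2-{4-[(5,7-dimethoxy-3-(4-methoxyphenyl)-4-oxochromen-8-yl)oxy]phenyl}propanal (keto-aldehyde drawn, enol tautomer expected, α-carbon racemic and labile) | COc1ccc(C(=O)C(C=O)c2ccc(Oc3c(OC)cc(OC)c4c(=O)c(-c5ccc(OC)cc5)coc34)cc2)c(OS(=O)(=O)C(F)(F)F)c1[Si](C)(C)C | intermediate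
27 | hexachloroethane | ClC(Cl)(Cl)C(Cl)(Cl)Cl | starting material
28 | potassium enolate of 26 (not isolated) | COc1ccc(C(=O)C(=C[O-])c2ccc(Oc3c(OC)cc(OC)c4c(=O)c(-c5ccc(OC)cc5)coc34)cc2)c(OS(=O)(=O)C(F)(F)F)c1[Si](C)(C)C.[K+] | intermediate
29 | aryne enolate, triple bond between the former triflate and silyl carbons (not isolated) | COC1=CC=C(C(=O)C(=C[O-])c2ccc(Oc3c(OC)cc(OC)c4c(=O)c(-c5ccc(OC)cc5)coc34)cc2)C#C1.[K+] | intermediate
30 | 8-potassio-7-methoxy-3-{4-[(5,7-dimethoxy-3-(4-methoxyphenyl)-4-oxochromen-8-yl)oxy]phenyl}chromen-4-one (not isolated) | COc1ccc2c(=O)c(-c3ccc(Oc4c(OC)cc(OC)c5c(=O)c(-c6ccc(OC)cc6)coc45)cc3)coc2c1[K] | intermediate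
31 | tetra-O-methyl bisoflavolin H (8-chloro-7-methoxy-3-{4-[(5,7-dimethoxy-3-(4-methoxyphenyl)-4-oxochromen-8-yl)oxy]phenyl}chromen-4-one) | COc1ccc2c(=O)c(-c3ccc(Oc4c(OC)cc(OC)c5c(=O)c(-c6ccc(OC)cc6)coc45)cc3)coc2c1Cl | intermediate
32 | bisoflavolin H (8-chloro-7-hydroxy-3-{4-[(5,7-dihydroxy-3-(4-hydroxyphenyl)-4-oxochromen-8-yl)oxy]phenyl}chromen-4-one) | O=c1c(-c2ccc(Oc3c(O)cc(O)c4c(=O)c(-c5ccc(O)cc5)coc34)cc2)coc2c(Cl)c(O)ccc12 | target

**Totals and risks**

Total step count: 15. Longest linear sequence: 11 steps (genistein 13 to target 32, steps 5–15); the 3-methoxyphenol branch contributes 4 steps before the union.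

Steps most likely to fail:

1. Step 14 (the labelled step). What may go wrong: protonation of the C8 anion before chlorine transfer; ring closure without an aryne through triflyl transfer to the enolate or direct displacement of triflate; C-chlorination of the enolate by C2Cl6. The fallback uses known chemistry and takes the chlorine from a building block; it sets out from benzyl chloride 21 and comes back at target 32. Zinc reagent 22, made from 21 as in step 11, would be carboxylated with CO2 (MgCl2, THF, 25 °C; aq. HCl work-up) to 2-{4-[(tri-O-methylgenistein-8-yl)oxy]phenyl}acetic acid F1. F1 would acylate commercial 2-chlororesorcinol in BF3·OEt2 at 85 °C (Friedel–Crafts acylation; only the equivalent C4/C6 positions are activated) to give the 3-chloro-2,4-dihydroxyphenyl benzyl ketone F2. DMF and MsCl added to the same medium (70 °C) would supply C2 and close the pyranone through the hydroxyl next to chlorine, giving the 8-chloro-7-hydroxyisoflavone F3. BBr3 as in step 15 would then remove the three remaining methyl ethers to give 32.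

2. Step 13. What may go wrong: migration of the triflyl group from the aryl oxygen to the enolate oxygen within 25, and loss of the new formyl group by retro-Claisen cleavage during work-up. The fallback sets out from 24 and comes back at 26. Ketone 24 would be condensed with DMF dimethyl acetal (toluene, 80 °C), an aminomethylenation that needs no metal enolate or alkoxide base, to give the enaminone F4. Brief hydrolysis with dilute aq. HCl in THF at 0 °C would then deliver 26.

3. Step 7. What may go wrong: protodeiodination during borylation of the doubly ortho-substituted iodide, and protodeboronation of the electron-rich boronate before it is oxidised. The fallback sets out from 15 and comes back at 19. The C8–O bond would be formed directly by Ullmann diaryl ether coupling of 15 with 4-hydroxybenzaldehyde (CuI, picolinic acid, K3PO4, DMSO, 90 °C), which bypasses phenol 17 and the SNAr of step 8; no new compound arises (F0).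

**Further compounds**

F1 | step 14 | 2-{4-[(5,7-dimethoxy-3-(4-methoxyphenyl)-4-oxochromen-8-yl)oxy]phenyl}acetic acid | COc1ccc(-c2coc3c(Oc4ccc(CC(=O)O)cc4)c(OC)cc(OC)c3c2=O)cc1
F2 | step 14 | 1-(3-chloro-2,4-dihydroxyphenyl)-2-{4-[(5,7-dimethoxy-3-(4-methoxyphenyl)-4-oxochromen-8-yl)oxy]phenyl}ethanone | O=C(Cc1ccc(Oc2c(OC)cc(OC)c3c(=O)c(-c4ccc(OC)cc4)coc23)cc1)c1ccc(O)c(Cl)c1O
F3 | step 14 | 8-chloro-7-hydroxy-3-{4-[(5,7-dimethoxy-3-(4-methoxyphenyl)-4-oxochromen-8-yl)oxy]phenyl}chromen-4-one | O=c1c(-c2ccc(Oc3c(OC)cc(OC)c4c(=O)c(-c5ccc(OC)cc5)coc34)cc2)coc2c(Cl)c(O)ccc12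
F4 | step 13 | 3-(dimethylamino)-1-[4-methoxy-2-(trifluoromethanesulfonyloxy)-3-(trimethylsilyl)phenyl]-2-{4-[(5,7-dimethoxy-3-(4-methoxyphenyl)-4-oxochromen-8-yl)oxy]phenyl}prop-2-en-1-one (double-bond geometry not fixed) | COc1ccc(C(=O)C(=CN(C)C)c2ccc(Oc3c(OC)cc(OC)c4c(=O)c(-c5ccc(OC)cc5)coc34)cc2)c(OS(=O)(=O)C(F)(F)F)c1[Si](C)(C)C
F0 | step 7 | none | none
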